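- I compared the maple run with itself. Target made per day was 0.00456 M d⁻¹ up to 8.00 d and 0.00453 M d⁻¹ up to 25.0 d, so its early rate r looked zero-order, indifferent to the starting material left.

common to all: initiator 20 mM
- maple: starting material 0.41 M; coupling partner 1.2 M; temperature 15 °C; run made earlier
- elm: starting material 0.63 M; coupling partner 1.2 M; temperature 35 °C; run made earlier
- Friday's: starting material 0.80 M; coupling partner 1.20 M; temperature 50 °C; time 20 d
- Tuesday's: starting material 0.50 M; coupling partner 1.20 M; temperature 20 °C; time 20 d

- maple (time / d: target / %): 8.00: 8.9; 25.0: 27.6; 50.0: 49.2; 60.0: 56.3; 80.0: 67.0; 120: 78.6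
- elm (time / d: target / %): 4.00: 33.9; 5.00: 40.3; 8.00: 55.5; 15.0: 71.7; 25.0: 76.4; 40.0: 77.0

(readings scatter by 0.5 percentage points)

1. which one finishes higher in amount of target, in percent of the starting material charged ("neither" within 2 percentage points) (Friday's / Tuesday's / neither)
2. amount of target at the end, in percent of the starting material charged, Friday's
3. amount of target at the end, in percent of the starting material charged, Tuesday's

- what was read earlier has a scatter of 0.5 percentage points, one standard deviation

- I held two times against each other: the time allowed, t, and the fill time τ, meaning the charge of starting material divided by r. Where t stood below τ, I took t/τ as the yield; where it stood above, I expected a ceiling.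
- The first elm reading gave 0.0534 M d⁻¹. Elm differed from maple in its charge as well as its temperature, and I assumed r indifferent to the charge. Spreading ln r evenly over the degrees, I got 0.00839 M d⁻¹ for Tuesday's and, more roughly, 0.340 M d⁻¹ for Friday's.
- Tuesday's fill time was 59.6 d, longer than 20 d, so my first answer was 33.6 %.
- I put that answer back. By my reckoning it meant 0.332 M of Tuesday's charge not turned to target, more than the 0.297 M not turned to target in maple at 25.0 d. Maple's slope fell to 0.00354 M d⁻¹ after that reading, so I kept r.
- Friday's fill time was 2.35 d, shorter than 20 d, so I expected Friday's at its ceiling, and I had no height for it better than the forecast's.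
- The forecast said Friday's, with 64 % for Friday's and 35 % for Tuesday's, the latter a little above my figure, and “At 50 °C, 20 d should reach the ceiling”.
- The flasks gave 64.2 % for Friday's and 35.0 % for Tuesday's, so Friday's finished higher.

    initiator → 2 initiating radical (k = 1.80 × 10⁻⁴ min⁻¹, Ea = 111 kJ mol⁻¹)
    starting material + initiating radical → capped initiator + first chain carrier (k = 2.50 × 10⁵ L mol⁻¹ min⁻¹, Ea = 15.0 kJ mol⁻¹)
    coupling partner + first chain carrier → target + second chain carrier (k = 14000 L mol⁻¹ min⁻¹, Ea = 47.0 kJ mol⁻¹)
    starting material + second chain carrier → by-product + first chain carrier (k = 7400 L mol⁻¹ min⁻¹, Ea = 44.0 kJ mol⁻¹)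
    first chain carrier → ended carrier (k = 260 min⁻¹, Ea = 77.0 kJ mol⁻¹)
    2 first chain carrier → ended chains A (k = 8.00 × 10⁷ L mol⁻¹ s⁻¹, Ea = 10.0 kJ mol⁻¹)
    2 second chain carrier → ended chains B (k = 4.00 × 10⁶ L mol⁻¹ s⁻¹, Ea = 22.0 kJ mol⁻¹)
    starting material + target → side product (k = 2.90 × 10⁻⁴ L mol⁻¹ min⁻¹, Ea = 95.0 kJ mol⁻¹)
    crystals ⇌ by-product, rate k9*(cs9 - [by-product]) while solid is left; crystals form when [by-product] > cs9 (solubility = 0.280 M, k = 0.0630 min⁻¹)
    (constants at 50 °C)

- Tuesday's kept 61 % of its charge, 0.307 M, still more than the maple level. A neighbouring flask, the same as Tuesday's but with 0.20 M of starting material, had a fill time of 23.8 d and a first answer of 84.0 %. But its charge stood below the maple level from the start, so the second round refused a constant r. That flask gave 51.5 %, with 46.5 % of its starting material left.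

The runs were computed for substances that don't exist; the scatter is artificial.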